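**Plan**

1. Retrosynthetic cuts, in order: the side-chain O–Si bond; in the dihydropyranone, C4′–C5′ and O1′–C6′, which leaves a 3-acetylcoumarin and a four-membered lactone; in the coumarin, C3=C4 and the lactone O1–C2 (Knoevenagel condensation and lactonisation); the aryl–CHO bond; the aryl–CH(CH3) bond (aryllithium plus trans-epoxide).
2. Enabling feature: the segment O1′–C2′H(CH3)–C3′H2–C4′(=O) of the six-membered vinylogous ester is, atom for atom, the ring of β-butyrolactone. C5′ and C6′ are the CH3 and C=O carbons of an enolisable acetyl group on coumarin C3, so the ring is the lactone with an enolate C=C inserted into its acyl–oxygen bond.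
3. Forward order: the benzene ring is dressed (CH3, side chain, CHO), the coumarin pyranone ring is closed by Knoevenagel condensation, and the dihydropyranone is made last by a two-atom ring expansion of the β-lactone with the dianion of the coumarin methyl ketone, followed by acid cyclodehydration and desilylation.
4. Stereochemistry: both side-chain centres come from (2R,3R)-2,3-dimethyloxirane by SN2 opening (inversion at the attacked carbon only). C2′(S) comes from (S)-β-butyrolactone and is carried through with its C–O bond intact.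

Key step: step 8

Remark: the side chain has the relative configuration that SN2 opening of trans-2,3-epoxybutane gives directly, so no inversion step is planned; compounds 1, 5, 12 and 14 are taken as purchased.

**Route**

Step 1
Reactants: 1 1,3-bis(benzyloxy)-5-bromobenzene
Product: 3 2,4-bis(benzyloxy)-6-bromobenzaldehyde, via iminium chloride 2 (not isolated)
Conditions: POCl3, DMF, 0 → 70 °C; then H2O
Reagents that add atoms: N,N-dimethylformamide CN(C)C=O; water O
Why: Vilsmeier–Haack formylation; the chloroiminium ion should attack para to one benzyloxy group and ortho to the other (next to Br), because at the site between the two alkoxy groups the iminium cannot become coplanar, and water hydrolyses iminium salt 2 to the aldehyde.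

Step 2
Reactants: 3 2,4-bis(benzyloxy)-6-bromobenzaldehyde
Product: 4 1,5-bis(benzyloxy)-3-bromo-2-methylbenzene
Conditions: Et3SiH, TFA, CH2Cl2, 0 °C → rt
Reagents that add atoms: none
Why: Ionic hydrogenation; the protonated aldehyde and then the benzylic cation, both stabilised by the ortho and para benzyloxy groups, should take up hydride from the silane to give the methyl group, leaving the aryl bromide and benzyl ethers intact.

Step 3
Reactants: 4 1,5-bis(benzyloxy)-3-bromo-2-methylbenzene; 5 (2R,3R)-2,3-dimethyloxirane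
Product: 7 (2R,3R)-3-[3,5-bis(benzyloxy)-2-methylphenyl]butan-2-ol, via aryllithium 6 (not isolated)
Conditions: n-BuLi, THF, −78 °C; then 5, BF3·OEt2, −78 °C; then H2O
Reagents that add atoms: none
Why: Bromine–lithium exchange followed by BF3-promoted SN2 opening of the C2-symmetric trans-epoxide (both carbons equivalent); backside attack inverts the attacked carbon and leaves the other untouched, which sets the (2R,3R) side chain.

Step 4
Reactants: 7 (2R,3R)-3-[3,5-bis(benzyloxy)-2-methylphenyl]butan-2-ol
Product: 8 tert-butyl{[(2R,3R)-3-[3,5-bis(benzyloxy)-2-methylphenyl]butan-2-yl]oxy}dimethylsilane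
Conditions: TBSOTf, 2,6-lutidine, CH2Cl2, 0 °C
Reagents that add atoms: tert-butyldimethylsilyl trifluoromethanesulfonate CC(C)(C)[Si](C)(C)OS(=O)(=O)C(F)(F)F
Why: Silyl ether formation at the secondary alcohol; masking this hydroxyl prevents lactol or quinone methide formation once the aldehyde is present and removes a competing alkoxide from step 8.

Step 5
Reactants: 8 tert-butyl{[(2R,3R)-3-[3,5-bis(benzyloxy)-2-methylphenyl]butan-2-yl]oxy}dimethylsilane
Product: 9 5-[(2R,3R)-3-[(tert-butyldimethylsilyl)oxy]butan-2-yl]-4-methylbenzene-1,3-diol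
Conditions: H2 (1 atm), 10% Pd/C, EtOAc, rt
Reagents that add atoms: none
Why: Hydrogenolysis of the two aryl benzyl ethers; the silyl ether (aprotic solvent) and the non-benzylic C–O bond of the side chain should not be touched.

Step 6
Reactants: 9 5-[(2R,3R)-3-[(tert-butyldimethylsilyl)oxy]butan-2-yl]-4-methylbenzene-1,3-diol
Product: 11 6-[(2R,3R)-3-[(tert-butyldimethylsilyl)oxy]butan-2-yl]-2,4-dihydroxy-5-methylbenzaldehyde, via iminium chloride 10 (not isolated)
Conditions: POCl3, DMF, MeCN, 0 °C → rt; then H2O, 40 °C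
Reagents that add atoms: N,N-dimethylformamide CN(C)C=O; water O
Why: Vilsmeier–Haack formylation of the free resorcinol under mild conditions; attack para to one hydroxyl and ortho to the other (the pattern of 5-alkylresorcinols) should be preferred over the site between the hydroxyls, and iminium salt 10 stays deactivated towards a second arene until it is hydrolysed.

Step 7
Reactants: 11 6-[(2R,3R)-3-[(tert-butyldimethylsilyl)oxy]butan-2-yl]-2,4-dihydroxy-5-methylbenzaldehyde; 12 ethyl acetoacetate
Product: 13 3-acetyl-5-[(2R,3R)-3-[(tert-butyldimethylsilyl)oxy]butan-2-yl]-7-hydroxy-6-methyl-2H-chromen-2-one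
Conditions: piperidine (cat.), AcOH (cat.), EtOH, 50 °C
Reagents that add atoms: none
Why: Knoevenagel condensation of the salicylaldehyde with the β-keto ester followed by lactonisation of the ortho-phenol onto the ethyl ester (classical 3-acetylcoumarin synthesis); the para-hydroxyl and the silyl ether are spectators.

Step 8
Reactants: 13 3-acetyl-5-[(2R,3R)-3-[(tert-butyldimethylsilyl)oxy]butan-2-yl]-7-hydroxy-6-methyl-2H-chromen-2-one; 14 (4S)-4-methyloxetan-2-one
Product: 17 5-[(2R,3R)-3-[(tert-butyldimethylsilyl)oxy]butan-2-yl]-7-hydroxy-6-methyl-3-[(2S)-2-methyl-4-oxo-3,4-dihydro-2H-pyran-6-yl]-2H-chromen-2-one, via dilithium phenoxide enolate 15 (not isolated), via hydroxy diketone 16 (not isolated)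
Conditions: LiHMDS (2.2 equiv), THF, −78 °C; then 14, −78 → −30 °C; AcOH; then TsOH·H2O (cat.), CH2Cl2, rt
Reagents that add atoms: none
Why: LiHMDS removes the phenol proton and then an acetyl CH3 proton of 13, and the carbon of dianion 15 adds to the strained carbonyl of 14; the tetrahedral intermediate collapses with acyl–oxygen cleavage, so that after the acetic acid quench the enolate C=C sits between C(=O) and O of the former four-membered ring in δ-hydroxy β-diketone 16 (Claisen condensation). The closest known reaction types are the acylative opening of β-lactones by lithium enolates, the C-acylation of phenoxide–enolate polyanions of hydroxyaryl methyl ketones, and the acid-catalysed cyclodehydration of δ-hydroxy β-diketones to 2,3-dihydro-4H-pyran-4-ones. The six-membered ring closes by 6-exo-trig attack of the δ-hydroxyl on the coumarin-bound carbonyl (hemiketal) and TsOH-promoted loss of water to the vinylogous ester, the only closure open to 16 because the other carbonyl would give a four-membered ring. No stereocentre is formed: C2′(S) comes from 14 with its C–O bond unbroken, and the side-chain centres are neither acidic nor involved. The step needs acyl- over alkyl-oxygen attack on 14 (hard lithium enolate, secondary and hindered C4 of the lactone), C- over O-acylation (the diketonate is the thermodynamic sink) and enolisation instead of conjugate addition at coumarin C4 (non-nucleophilic amide base, C4 shielded by the peri C5 side chain and deactivated by the 7-oxido group). Because the product stays a diketonate until the quench and the pyranone forms only under acid, base-induced retro-oxa-Michael racemisation of C2′ should not occur.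

Step 9
Reactants: 17 5-[(2R,3R)-3-[(tert-butyldimethylsilyl)oxy]butan-2-yl]-7-hydroxy-6-methyl-3-[(2S)-2-methyl-4-oxo-3,4-dihydro-2H-pyran-6-yl]-2H-chromen-2-one
Product: 18 7-hydroxy-5-[(2R,3R)-3-hydroxybutan-2-yl]-6-methyl-3-[(2S)-2-methyl-4-oxo-3,4-dihydro-2H-pyran-6-yl]-2H-chromen-2-one
Conditions: HF·pyridine, THF, 0 °C → rt
Reagents that add atoms: none
Why: Cleavage of the secondary silyl ether with HF·pyridine; the acidic, non-basic medium should leave the vinylogous ester, the coumarin and the base-sensitive C2′ centre untouched.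

**Compound list**

1 | 1,3-bis(benzyloxy)-5-bromobenzene | Brc1cc(OCc2ccccc2)cc(OCc2ccccc2)c1 | starting material
2 | {[2,4-bis(benzyloxy)-6-bromophenyl]methylidene}dimethylazanium chloride | C[N+](C)=Cc1c(Br)cc(OCc2ccccc2)cc1OCc1ccccc1.[Cl-] | intermediate
3 | 2,4-bis(benzyloxy)-6-bromobenzaldehyde | O=Cc1c(Br)cc(OCc2ccccc2)cc1OCc1ccccc1 | intermediate
4 | 1,5-bis(benzyloxy)-3-bromo-2-methylbenzene | Cc1c(Br)cc(OCc2ccccc2)cc1OCc1ccccc1 | intermediate
5 | (2R,3R)-2,3-dimethyloxirane (trans-2,3-epoxybutane) | C[C@H]1O[C@@H]1C | starting material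
6 | [3,5-bis(benzyloxy)-2-methylphenyl]lithium | [Li]c1cc(OCc2ccccc2)cc(OCc2ccccc2)c1C | intermediate
7 | (2R,3R)-3-[3,5-bis(benzyloxy)-2-methylphenyl]butan-2-ol | C[C@@H](O)[C@H](C)c1cc(OCc2ccccc2)cc(OCc2ccccc2)c1C | intermediate
8 | tert-butyl{[(2R,3R)-3-[3,5-bis(benzyloxy)-2-methylphenyl]butan-2-yl]oxy}dimethylsilane | C[C@@H](O[Si](C)(C)C(C)(C)C)[C@H](C)c1cc(OCc2ccccc2)cc(OCc2ccccc2)c1C | intermediate
9 | 5-[(2R,3R)-3-[(tert-butyldimethylsilyl)oxy]butan-2-yl]-4-methylbenzene-1,3-diol | C[C@@H](O[Si](C)(C)C(C)(C)C)[C@H](C)c1cc(O)cc(O)c1C | intermediate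
10 | {[6-[(2R,3R)-3-[(tert-butyldimethylsilyl)oxy]butan-2-yl]-2,4-dihydroxy-5-methylphenyl]methylidene}dimethylazanium chloride | C[C@@H](O[Si](C)(C)C(C)(C)C)[C@H](C)c1c(C=[N+](C)C)c(O)cc(O)c1C.[Cl-] | intermediate
11 | 6-[(2R,3R)-3-[(tert-butyldimethylsilyl)oxy]butan-2-yl]-2,4-dihydroxy-5-methylbenzaldehyde | C[C@@H](O[Si](C)(C)C(C)(C)C)[C@H](C)c1c(C=O)c(O)cc(O)c1C | intermediate
12 | ethyl acetoacetate (ethyl 3-oxobutanoate) | CCOC(=O)CC(C)=O | starting material
13 | 3-acetyl-5-[(2R,3R)-3-[(tert-butyldimethylsilyl)oxy]butan-2-yl]-7-hydroxy-6-methyl-2H-chromen-2-one | Cc1c(O)cc2oc(=O)c(C(C)=O)cc2c1[C@@H](C)[C@@H](C)O[Si](C)(C)C(C)(C)C | intermediate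
14 | (4S)-4-methyloxetan-2-one ((S)-β-butyrolactone) | C[C@H]1CC(=O)O1 | starting material
15 | dilithium 5-[(2R,3R)-3-[(tert-butyldimethylsilyl)oxy]butan-2-yl]-6-methyl-3-(1-oxidoethenyl)-2-oxo-2H-chromen-7-olate | [Li+].[Li+].Cc1c([O-])cc2oc(=O)c(C(=C)[O-])cc2c1[C@@H](C)[C@@H](C)O[Si](C)(C)C(C)(C)C | intermediate
16 | (5S)-1-{5-[(2R,3R)-3-[(tert-butyldimethylsilyl)oxy]butan-2-yl]-7-hydroxy-6-methyl-2-oxo-2H-chromen-3-yl}-5-hydroxyhexane-1,3-dione | Cc1c(O)cc2oc(=O)c(C(=O)CC(=O)C[C@H](C)O)cc2c1[C@@H](C)[C@@H](C)O[Si](C)(C)C(C)(C)C | intermediate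
17 | 5-[(2R,3R)-3-[(tert-butyldimethylsilyl)oxy]butan-2-yl]-7-hydroxy-6-methyl-3-[(2S)-2-methyl-4-oxo-3,4-dihydro-2H-pyran-6-yl]-2H-chromen-2-one | Cc1c(O)cc2oc(=O)c(C3=CC(=O)C[C@H](C)O3)cc2c1[C@@H](C)[C@@H](C)O[Si](C)(C)C(C)(C)C | intermediate
18 | 7-hydroxy-5-[(2R,3R)-3-hydroxybutan-2-yl]-6-methyl-3-[(2S)-2-methyl-4-oxo-3,4-dihydro-2H-pyran-6-yl]-2H-chromen-2-one | Cc1c(O)cc2oc(=O)c(C3=CC(=O)C[C@H](C)O3)cc2c1[C@@H](C)[C@@H](C)O | target

**Step count and risks**

Total step count: 9. Longest linear sequence: 9 steps (1 → 18); 5, 12 and 14 enter as purchased reagents.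

Steps most likely to fail:

Step 8. What may go wrong: conjugate addition of amide or enolate to coumarin C4 (self-condensation), deprotonation of the lactone by the excess base, or alkyl–oxygen instead of acyl–oxygen cleavage of the lactone. The fallback sets out from 11 (with 12 and 14) and comes back at 17. The same two-atom ring expansion is run on a simple nucleophile: 12 is deprotonated twice (NaH, then n-BuLi, THF, 0 °C) to the ethyl acetoacetate dianion F1, whose terminal carbon acylates on the carbonyl of 14 at −78 °C to give, after an acetic acid quench, ethyl (7S)-7-hydroxy-3,5-dioxooctanoate F2. Catalytic TsOH in CH2Cl2 closes this to ethyl 2-[(2S)-2-methyl-4-oxo-3,4-dihydro-2H-pyran-6-yl]acetate F3. Knoevenagel condensation of F3 with aldehyde 11 (piperidinium acetate, EtOH, rt) and lactonisation then give 17, so that no strong base meets the coumarin.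

Step 6. What may go wrong: formylation at the ring position between the two hydroxyls, or condensation of the new aldehyde with a second molecule of the resorcinol. The fallback sets out from 7 and comes back at 13. The free side-chain hydroxyl is used as a tether: 7 with trimethyl orthoformate and catalytic TMSOTf (CH2Cl2, −20 °C) forms a mixed orthoester whose dialkoxycarbenium ion can only reach the ring carbon ortho to the side chain, giving the cyclic acetal (3R,4R)-6,8-bis(benzyloxy)-1-methoxy-3,4,5-trimethylisochromane F4. Hydrogenolysis (H2, Pd/C, EtOAc) gives (3R,4R)-1-methoxy-3,4,5-trimethylisochromane-6,8-diol F5. This masked hydroxy aldehyde is condensed with 12 (piperidinium acetate, EtOH, 50 °C; the acetal opens in the flask) to 3-acetyl-7-hydroxy-5-[(2R,3R)-3-hydroxybutan-2-yl]-6-methyl-2H-chromen-2-one F6. TBSOTf and 2,6-lutidine give 3-acetyl-7-[(tert-butyldimethylsilyl)oxy]-5-[(2R,3R)-3-[(tert-butyldimethylsilyl)oxy]butan-2-yl]-6-methyl-2H-chromen-2-one F7, and KHF2 in MeOH removes the phenolic silyl group selectively to return to 13.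

Step 7. What may go wrong: slow intermolecular condensation at the doubly ortho-substituted aldehyde, so that the amine degrades the materials before the coumarin forms. The fallback sets out from 11 and comes back at 13. The carbon nucleophile is first tied to the phenol: heating 11 with 2,2,6-trimethyl-4H-1,3-dioxin-4-one (2.2 equiv, toluene, 110 °C) releases acetylketene, which acylates both phenols to give 4-formyl-5-[(2R,3R)-3-[(tert-butyldimethylsilyl)oxy]butan-2-yl]-6-methyl-1,3-phenylene bis(3-oxobutanoate) F8. Catalytic Et3N closes the ortho-formyl ester by intramolecular Knoevenagel condensation to 3-acetyl-5-[(2R,3R)-3-[(tert-butyldimethylsilyl)oxy]butan-2-yl]-6-methyl-2-oxo-2H-chromen-7-yl 3-oxobutanoate F9, and K2CO3 in MeOH at 0 °C cleaves the remaining aryl ester to give 13.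

**Further compounds**

F1 | step 8 | ethyl acetoacetate dianion (sodium lithium salt) | [Na+].[Li+].CCOC(=O)[CH-]C(=O)[CH2-]
F2 | step 8 | ethyl (7S)-7-hydroxy-3,5-dioxooctanoate | CCOC(=O)CC(=O)CC(=O)C[C@H](C)O
F3 | step 8 | ethyl 2-[(2S)-2-methyl-4-oxo-3,4-dihydro-2H-pyran-6-yl]acetate | CCOC(=O)CC1=CC(=O)C[C@H](C)O1
F4 | step 6 | (3R,4R)-6,8-bis(benzyloxy)-1-methoxy-3,4,5-trimethylisochromane (C1 epimers) | COC1O[C@H](C)[C@H](C)c2c(C)c(OCc3ccccc3)cc(OCc3ccccc3)c12
F5 | step 6 | (3R,4R)-1-methoxy-3,4,5-trimethylisochromane-6,8-diol (C1 epimers) | COC1O[C@H](C)[C@H](C)c2c(C)c(O)cc(O)c12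
F6 | step 6 | 3-acetyl-7-hydroxy-5-[(2R,3R)-3-hydroxybutan-2-yl]-6-methyl-2H-chromen-2-one | Cc1c(O)cc2oc(=O)c(C(C)=O)cc2c1[C@@H](C)[C@@H](C)O
F7 | step 6 | 3-acetyl-7-[(tert-butyldimethylsilyl)oxy]-5-[(2R,3R)-3-[(tert-butyldimethylsilyl)oxy]butan-2-yl]-6-methyl-2H-chromen-2-one | Cc1c(O[Si](C)(C)C(C)(C)C)cc2oc(=O)c(C(C)=O)cc2c1[C@@H](C)[C@@H](C)O[Si](C)(C)C(C)(C)C
F8 | step 7 | 4-formyl-5-[(2R,3R)-3-[(tert-butyldimethylsilyl)oxy]butan-2-yl]-6-methyl-1,3-phenylene bis(3-oxobutanoate) | C[C@@H](O[Si](C)(C)C(C)(C)C)[C@H](C)c1c(C=O)c(OC(=O)CC(C)=O)cc(OC(=O)CC(C)=O)c1C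
F9 | step 7 | 3-acetyl-5-[(2R,3R)-3-[(tert-butyldimethylsilyl)oxy]butan-2-yl]-6-methyl-2-oxo-2H-chromen-7-yl 3-oxobutanoate | Cc1c(OC(=O)CC(C)=O)cc2oc(=O)c(C(C)=O)cc2c1[C@@H](C)[C@@H](C)O[Si](C)(C)C(C)(C)C
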